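## Retrosynthetic overview

1. Numbering: C7/C8/C9 is the three-carbon unit of the furofuran attached to the benzofuran ring, C7'/C8'/C9' the unit attached to the syringyl ring. The last step removes three silyl ethers with fluoride.
2. Key disconnection: the ring-fusion bond C8–C8' and the benzylic bond C7–O(C9') are opened together, giving an acyclic (E)-cinnamyl ether of a 1-aryl-2,3-epoxypropanol. Forward, titanocene(III) opens the epoxide, the radical cyclises 5-exo, and iodine triggers a radical–polar crossover etherification: both oxolane rings and C8', C8 and C7 arise in one operation.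
3. Enabling feature: C8'–C9'H2–O is a latent terminal oxirane; the ether oxygen between C7' and C9 holds the C8' radical 1,6 to the C8=C7 styrene; C7 is benzylic and para to the dihydrobenzofuran ring oxygen, so its radical can be oxidised and captured by the C9' oxygen.
4. The precursor comes from two enantiopure pieces joined by cross-metathesis: the allyl ether of a syringyl epoxy alcohol (Sharpless kinetic resolution sets C7') and a 5-vinyl-2,3-cis-dihydrobenzofuran (Rh(II) asymmetric C–H insertion sets C2/C3).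
5. Ring order: dihydrobenzofuran ring (step 10), then oxolane O/C7'/C8'/C8/C9 (radical) and oxolane O/C9'/C8'/C8/C7 (ionic), both in the key step.

Key step: step 15

Remark on the chemistry: the target as drawn has a 2,3-cis (2S,3S) dihydrobenzofuran and a (7S,8R,7'S,8'R) di-exo furofuran, and the route is built for exactly this isomer. The sense of induction of Rh2(R-PTTL)4 (step 10) and of the D-(−)-DIPT resolution (step 3) is assigned by analogy with the parent substrate classes. Titanocene species are written with σ-bonded cyclopentadienyl rings in SMILES.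

## Route

Step 1
Reactants: 1 syringaldehyde (4-hydroxy-3,5-dimethoxybenzaldehyde)
Product: 2 3,5-dimethoxy-4-(triisopropylsilyloxy)benzaldehyde
Conditions: TIPSCl, imidazole, DMAP (cat.), DMF, rt to 40 °C
Reagents that add atoms: chlorotriisopropylsilane, CC(C)[Si](Cl)(C(C)C)C(C)C
Why: Imidazole-promoted O-silylation of the phenol; the TIPS aryl ether should survive the Grignard, alkoxide, Ru and Ti(III) steps and leave with fluoride at the end.

Step 2
Reactants: 2 3,5-dimethoxy-4-(triisopropylsilyloxy)benzaldehyde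
Product: 3 rac-1-[3,5-dimethoxy-4-(triisopropylsilyloxy)phenyl]prop-2-en-1-ol
Conditions: vinylMgBr, THF, −78 to 0 °C; aq. NH4Cl
Reagents that add atoms: vinylmagnesium bromide, C=C[Mg]Br
Why: Grignard 1,2-addition to the aldehyde gives the racemic aryl vinyl carbinol required for kinetic resolution.

Step 3
Reactants: 3 rac-1-[3,5-dimethoxy-4-(triisopropylsilyloxy)phenyl]prop-2-en-1-ol
Product: 4 (R)-[3,5-dimethoxy-4-(triisopropylsilyloxy)phenyl][(2S)-oxiran-2-yl]methanol (erythro epoxy alcohol)
Conditions: Ti(OiPr)4 (0.2 equiv), D-(−)-DIPT (0.25 equiv), TBHP (0.45 equiv), 4 Å MS, CH2Cl2, −20 °C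
Reagents that add atoms: tert-butyl hydroperoxide, CC(C)(C)OO
Why: Sharpless kinetic resolution, in which D-(−)-DIPT should epoxidise the (S)-carbinol enantiomer fast and anti to the aryl group to give the erythro epoxy alcohol, fixing the future C7' centre, while the unreacted (R)-enantiomer of 3 is removed by chromatography (conversion held near 45 %).

Step 4
Reactants: 4 (R)-[3,5-dimethoxy-4-(triisopropylsilyloxy)phenyl][(2S)-oxiran-2-yl]methanol
Product: 5 (2S)-2-[(R)-(allyloxy)[3,5-dimethoxy-4-(triisopropylsilyloxy)phenyl]methyl]oxirane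
Conditions: allyl bromide (3 equiv), NaH, TBAI (cat.), THF/DMF, 0 °C
Reagents that add atoms: allyl bromide, C=CCBr
Why: Williamson etherification in which the alkoxide is generated in the presence of excess allyl bromide at 0 °C so that O-allylation outruns Payne rearrangement; no stereocentre is touched.

Step 5
Reactants: 6 vanillin (4-hydroxy-3-methoxybenzaldehyde)
Product: 7 3-methoxy-4-(triisopropylsilyloxy)benzaldehyde
Conditions: TIPSCl, imidazole, DMF, rt
Reagents that add atoms: chlorotriisopropylsilane, CC(C)[Si](Cl)(C(C)C)C(C)C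
Why: Phenol silylation as in step 1.

Step 6
Reactants: 7 3-methoxy-4-(triisopropylsilyloxy)benzaldehyde
Product: 8 [3-methoxy-4-(triisopropylsilyloxy)phenyl]methanol
Conditions: NaBH4, MeOH/THF, 0 °C
Reagents that add atoms: none
Why: Borohydride reduction of the aldehyde to the benzylic alcohol; the aryl TIPS ether is stable at 0 °C.

Step 7
Reactants: 9 4-bromo-2-methoxyphenol
Product: 10 4-bromo-2-iodo-6-methoxyphenol
Conditions: I2, KI, NaHCO3, H2O/THF, 0 °C to rt
Reagents that add atoms: iodine, II
Why: Electrophilic aromatic iodination of the phenoxide, directed to the free ortho position of the O− group because the para position carries bromine.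

Step 8
Reactants: 10 4-bromo-2-iodo-6-methoxyphenol, 8 [3-methoxy-4-(triisopropylsilyloxy)phenyl]methanol
Product: 11 5-bromo-1-iodo-3-methoxy-2-{[3-methoxy-4-(triisopropylsilyloxy)benzyl]oxy}benzene
Conditions: PPh3, DIAD, THF, 0 °C to rt
Reagents that add atoms: none
Why: Mitsunobu etherification of the acidic dihalophenol with the primary benzylic alcohol under neutral conditions, which avoids a labile p-silyloxybenzyl halide.

Step 9
Reactants: 11 5-bromo-1-iodo-3-methoxy-2-{[3-methoxy-4-(triisopropylsilyloxy)benzyl]oxy}benzene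
Product: 12 ethyl 2-(5-bromo-3-methoxy-2-{[3-methoxy-4-(triisopropylsilyloxy)benzyl]oxy}phenyl)-2-diazoacetate
Conditions: N2CHCO2Et (2 equiv), Pd(PPh3)4 (10 mol %), Ag2CO3 (0.5 equiv), Et3N, toluene, rt
Reagents that add atoms: ethyl diazoacetate, CCOC(=O)C=[N+]=[N-]
Why: Palladium-catalysed cross-coupling of an aryl iodide with a diazoacetate, which arylates the diazo carbon with retention of the diazo group; Pd(PPh3)4 at room temperature should insert into C–I and leave C–Br.

Step 10
Reactants: 12 ethyl 2-(5-bromo-3-methoxy-2-{[3-methoxy-4-(triisopropylsilyloxy)benzyl]oxy}phenyl)-2-diazoacetate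
Product: 13 ethyl (2S,3R)-5-bromo-7-methoxy-2-[3-methoxy-4-(triisopropylsilyloxy)phenyl]-2,3-dihydrobenzofuran-3-carboxylate (2,3-cis)
Conditions: Rh2(R-PTTL)4 (2 mol %), toluene, −60 °C
Reagents that add atoms: none
Why: Rh(II)-carbenoid intramolecular 1,5 C–H insertion into the benzylic C–H next to the ether oxygen, in which the chiral N-phthaloyl-tert-leucinate catalyst should set both new centres and give the kinetic 2,3-cis ester (the antipodal catalyst is used should the sense prove opposite).

Step 11
Reactants: 13 ethyl (2S,3R)-5-bromo-7-methoxy-2-[3-methoxy-4-(triisopropylsilyloxy)phenyl]-2,3-dihydrobenzofuran-3-carboxylate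
Product: 14 [(2S,3S)-5-bromo-7-methoxy-2-[3-methoxy-4-(triisopropylsilyloxy)phenyl]-2,3-dihydrobenzofuran-3-yl]methanol (2,3-cis)
Conditions: DIBAL-H (3 equiv), CH2Cl2, −78 °C; Rochelle salt
Reagents that add atoms: none
Why: Hydride reduction of the ester to the primary alcohol under cold, non-basic conditions, so the epimerisable C3 centre of the cis ester is not touched (the descriptor changes from 3R to 3S only through CIP priorities).

Step 12
Reactants: 14 [(2S,3S)-5-bromo-7-methoxy-2-[3-methoxy-4-(triisopropylsilyloxy)phenyl]-2,3-dihydrobenzofuran-3-yl]methanol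
Product: 15 (2S,3S)-5-bromo-3-[(tert-butyldimethylsilyloxy)methyl]-7-methoxy-2-[3-methoxy-4-(triisopropylsilyloxy)phenyl]-2,3-dihydrobenzofuran
Conditions: TBSCl, imidazole, CH2Cl2/DMF, rt
Reagents that add atoms: tert-butyldimethylsilyl chloride, CC(C)(C)[Si](C)(C)Cl
Why: Silylation of the primary alcohol, so that no free OH can protonate the benzylic titanium intermediate of the key step.

Step 13
Reactants: 15 (2S,3S)-5-bromo-3-[(tert-butyldimethylsilyloxy)methyl]-7-methoxy-2-[3-methoxy-4-(triisopropylsilyloxy)phenyl]-2,3-dihydrobenzofuran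
Product: 16 (2S,3S)-3-[(tert-butyldimethylsilyloxy)methyl]-7-methoxy-2-[3-methoxy-4-(triisopropylsilyloxy)phenyl]-5-vinyl-2,3-dihydrobenzofuran
Conditions: vinylBpin, Pd(dppf)Cl2 (5 mol %), K3PO4, dioxane/H2O, 80 °C
Reagents that add atoms: vinylboronic acid pinacol ester, C=CB1OC(C)(C)C(C)(C)O1
Why: Suzuki–Miyaura vinylation of the aryl bromide; the silyl ethers and the cis-dihydrobenzofuran should be inert to the mild phosphate base.

Step 14
Reactants: 16 (2S,3S)-3-[(tert-butyldimethylsilyloxy)methyl]-7-methoxy-2-[3-methoxy-4-(triisopropylsilyloxy)phenyl]-5-vinyl-2,3-dihydrobenzofuran, 5 (2S)-2-[(R)-(allyloxy)[3,5-dimethoxy-4-(triisopropylsilyloxy)phenyl]methyl]oxirane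
Product: 17 (2S)-2-[(R)-{[(E)-3-{(2S,3S)-3-[(tert-butyldimethylsilyloxy)methyl]-7-methoxy-2-[3-methoxy-4-(triisopropylsilyloxy)phenyl]-2,3-dihydrobenzofuran-5-yl}prop-2-en-1-yl]oxy}[3,5-dimethoxy-4-(triisopropylsilyloxy)phenyl]methyl]oxirane
Conditions: Hoveyda–Grubbs II (5 mol %), 5 (2.5 equiv), CH2Cl2, 40 °C
Reagents that add atoms: none
Why: Olefin cross-metathesis between the slowly homodimerising styrene and an excess of the terminal allyl ether should give the E-cinnamyl ether under thermodynamic control; epoxide, silyl ethers and all stereocentres are inert to the Ru carbene.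

Step 15
Reactants: 17 the (E)-cinnamyl epoxy ether of step 14
Product: 20 tris-silyl ether of the target (7S,8R,7'S,8'R furofuran; 2S,3S dihydrobenzofuran; two aryl OTIPS; one CH2OTBS), via bis-titanium oxolane 18 (not isolated), via benzylic iodide titanium alkoxide 19 (not isolated)
Conditions: Cp2TiCl2 (2.5 equiv), Zn dust, THF, rt, Cp2TiCl solution added slowly to 17; then I2 (1.3 equiv), rt to 45 °C; aq. Na2S2O3
Reagents that add atoms: none
Why: Cp2TiCl opens the terminal oxirane homolytically at the more substituted carbon to give the C8' radical bearing the C9'H2–O–Ti group; this adds 5-exo-trig to C8 of the styrene (first oxolane: O, C7', C8', C8, C9) and the resulting C7 benzylic radical is captured by a second Cp2TiCl as 18, whose C7–Ti bond iodine converts into the benzylic iodide 19, which ionises to the p-alkoxybenzyl (quinone-methide-type) cation stabilised by the dihydrobenzofuran ring oxygen and is captured by the C9' titanium alkoxide (second oxolane: 5-exo closure with the C7=aryl bond exocyclic). The closest known reaction type is the titanocene(III) epoxide-opening radical cyclisation with iodine-induced ring closure that converts epoxy cinnamyl ethers into 2,6-diaryl furofuran lignans. C8' and C8 are controlled by the existing C7' centre through a chair-like 5-hexenyl radical transition state, in which the C7' aryl sits pseudo-equatorial and ends trans to C9', and the usual 1,5-cis preference places C9' and the C7 arm cis, the only arrangement that allows the second closure. C7 is controlled in the ionic closure, where cis ring fusion is geometrically enforced and the benzofuranyl group takes the exo (convex) position. The step needs regioselective opening to the secondary radical (secured by Ti(III)), 5-exo over 6-endo addition (secured by the benzylic radical formed at C7) and cyclisation faster than β-elimination of the β-titanoxy radical (secured by slow addition and the activated styrene); the oxirane stereocentre is erased, so only C7' has to be set beforehand.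

Step 16
Reactants: 20 tris-silyl ether of the target
Product: 21 target, 4-[(7S,8R,7'S,8'R)-furofuran-7'-yl]-2,6-dimethoxyphenol carrying at C7 the (2S,3S)-2-(4-hydroxy-3-methoxyphenyl)-3-(hydroxymethyl)-7-methoxy-2,3-dihydrobenzofuran-5-yl group (CNP0126146.1)
Conditions: TBAF (4 equiv), AcOH (4 equiv), THF, 0 °C to rt
Reagents that add atoms: none
Why: Fluoride cleavage of the two aryl TIPS ethers and the primary TBS ether, buffered with acetic acid so that no free phenoxide can open the p-hydroxybenzyl aryl ether (dihydrobenzofuran C2–O) through a quinone methide and epimerise the cis ring.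

## Compound list

1 | syringaldehyde | COc1cc(C=O)cc(OC)c1O | starting material
2 | 3,5-dimethoxy-4-(triisopropylsilyloxy)benzaldehyde | COc1cc(C=O)cc(OC)c1O[Si](C(C)C)(C(C)C)C(C)C | intermediate
3 | rac-1-[3,5-dimethoxy-4-(triisopropylsilyloxy)phenyl]prop-2-en-1-ol | C=CC(O)c1cc(OC)c(O[Si](C(C)C)(C(C)C)C(C)C)c(OC)c1 | intermediate
4 | (R)-[3,5-dimethoxy-4-(triisopropylsilyloxy)phenyl][(2S)-oxiran-2-yl]methanol | O[C@@H]([C@@H]1CO1)c2cc(OC)c(O[Si](C(C)C)(C(C)C)C(C)C)c(OC)c2 | intermediate
5 | (2S)-2-[(R)-(allyloxy)[3,5-dimethoxy-4-(triisopropylsilyloxy)phenyl]methyl]oxirane | C=CCO[C@@H]([C@@H]1CO1)c2cc(OC)c(O[Si](C(C)C)(C(C)C)C(C)C)c(OC)c2 | intermediate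
6 | vanillin | COc1cc(C=O)ccc1O | starting material
7 | 3-methoxy-4-(triisopropylsilyloxy)benzaldehyde | COc1cc(C=O)ccc1O[Si](C(C)C)(C(C)C)C(C)C | intermediate
8 | [3-methoxy-4-(triisopropylsilyloxy)phenyl]methanol | COc1cc(CO)ccc1O[Si](C(C)C)(C(C)C)C(C)C | intermediate
9 | 4-bromo-2-methoxyphenol | COc1cc(Br)ccc1O | starting material
10 | 4-bromo-2-iodo-6-methoxyphenol | COc1cc(Br)cc(I)c1O | intermediate
11 | 5-bromo-1-iodo-3-methoxy-2-{[3-methoxy-4-(triisopropylsilyloxy)benzyl]oxy}benzene | COc1cc(Br)cc(I)c1OCc2ccc(O[Si](C(C)C)(C(C)C)C(C)C)c(OC)c2 | intermediate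
12 | ethyl 2-(5-bromo-3-methoxy-2-{[3-methoxy-4-(triisopropylsilyloxy)benzyl]oxy}phenyl)-2-diazoacetate | CCOC(=O)C(=[N+]=[N-])c1cc(Br)cc(OC)c1OCc2ccc(O[Si](C(C)C)(C(C)C)C(C)C)c(OC)c2 | intermediate
13 | ethyl (2S,3R)-5-bromo-7-methoxy-2-[3-methoxy-4-(triisopropylsilyloxy)phenyl]-2,3-dihydrobenzofuran-3-carboxylate (cis) | COc1cc([C@H]2Oc3c(OC)cc(Br)cc3[C@H]2C(=O)OCC)ccc1O[Si](C(C)C)(C(C)C)C(C)C | intermediate
14 | [(2S,3S)-5-bromo-7-methoxy-2-[3-methoxy-4-(triisopropylsilyloxy)phenyl]-2,3-dihydrobenzofuran-3-yl]methanol (cis) | COc1cc([C@H]2Oc3c(OC)cc(Br)cc3[C@H]2CO)ccc1O[Si](C(C)C)(C(C)C)C(C)C | intermediate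
15 | (2S,3S)-5-bromo-3-[(tert-butyldimethylsilyloxy)methyl]-7-methoxy-2-[3-methoxy-4-(triisopropylsilyloxy)phenyl]-2,3-dihydrobenzofuran | COc1cc([C@H]2Oc3c(OC)cc(Br)cc3[C@H]2CO[Si](C)(C)C(C)(C)C)ccc1O[Si](C(C)C)(C(C)C)C(C)C | intermediate
16 | (2S,3S)-3-[(tert-butyldimethylsilyloxy)methyl]-7-methoxy-2-[3-methoxy-4-(triisopropylsilyloxy)phenyl]-5-vinyl-2,3-dihydrobenzofuran | COc1cc([C@H]2Oc3c(OC)cc(C=C)cc3[C@H]2CO[Si](C)(C)C(C)(C)C)ccc1O[Si](C(C)C)(C(C)C)C(C)C | intermediate
17 | (E)-cinnamyl epoxy ether: (R)-carbinol ether, (S)-oxirane, (2S,3S)-dihydrobenzofuran | COc1cc([C@H]2Oc3c(OC)cc(/C=C/CO[C@@H]([C@@H]4CO4)c5cc(OC)c(O[Si](C(C)C)(C(C)C)C(C)C)c(OC)c5)cc3[C@H]2CO[Si](C)(C)C(C)(C)C)ccc1O[Si](C(C)C)(C(C)C)C(C)C | intermediate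
18 | bis-titanium oxolane: (2S,3R,4R)-2-aryl-3-(Cp2ClTi–OCH2)-4-[CH(TiCp2Cl)(benzofuranyl)]oxolane, C7 undefined | COc1cc([C@H]2Oc3c(OC)cc(C([Ti](Cl)(C4C=CC=C4)C4C=CC=C4)[C@H]5CO[C@H](c6cc(OC)c(O[Si](C(C)C)(C(C)C)C(C)C)c(OC)c6)[C@H]5CO[Ti](Cl)(C7C=CC=C7)C7C=CC=C7)cc3[C@H]2CO[Si](C)(C)C(C)(C)C)ccc1O[Si](C(C)C)(C(C)C)C(C)C | intermediate (not isolated)
19 | benzylic iodide titanium alkoxide: as 18 with C7–I in place of C7–Ti | COc1cc([C@H]2Oc3c(OC)cc(C(I)[C@H]5CO[C@H](c6cc(OC)c(O[Si](C(C)C)(C(C)C)C(C)C)c(OC)c6)[C@H]5CO[Ti](Cl)(C7C=CC=C7)C7C=CC=C7)cc3[C@H]2CO[Si](C)(C)C(C)(C)C)ccc1O[Si](C(C)C)(C(C)C)C(C)C | intermediate (not isolated)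
20 | tris-silyl ether of the target | COc1cc([C@H]2Oc3c(OC)cc([C@H]4OC[C@H]5[C@@H]4CO[C@@H]5c4cc(OC)c(O[Si](C(C)C)(C(C)C)C(C)C)c(OC)c4)cc3[C@H]2CO[Si](C)(C)C(C)(C)C)ccc1O[Si](C(C)C)(C(C)C)C(C)C | intermediate
21 | CNP0126146.1 | COc1cc([C@H]2Oc3c(OC)cc([C@H]4OC[C@H]5[C@@H]4CO[C@@H]5c4cc(OC)c(O)c(OC)c4)cc3[C@H]2CO)ccc1O | target

## Step count and risks

Total step count: 16. Longest linear sequence: 11 steps (from vanillin 6: steps 5, 6, 8, 9, 10, 11, 12, 13, 14, 15, 16).

Steps most likely to fail:

1. Step 15 (key step). The benzylic titanium species may be protonated or reduced before iodine intercepts it, stopping at the monocyclic stage. The Lewis-acidic Ti(IV)/iodide medium may also ionise benzylic C–O bonds, with loss of the exo configuration at C7 or cis-to-trans isomerisation of the dihydrobenzofuran. Fallback: the two ring closures are decoupled. Setting out from 17, the same Ti(III) cyclisation is run but quenched with aqueous NaH2PO4 instead of iodine, to isolate the reductively terminated (2S,3R,4R)-oxolane alcohol F1. The second ring is then closed under neutral conditions by a hypoiodite (Suárez-type) reaction (PhI(OAc)2, I2, NaHCO3, cyclohexane/CH2Cl2, visible light, rt). The C9' alkoxy radical abstracts the δ benzylic hydrogen at C7 by 1,5-hydrogen transfer, and the benzylic radical is oxidised and closed onto oxygen. The route is rejoined at 20.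

2. Step 10. Enantiofacial discrimination in the carbenoid insertion may be insufficient for this more substituted, electron-rich substrate, so that 13 and hence 14 are obtained with inadequate enantiomeric purity. Fallback: classical resolution instead of catalyst control. Setting out from scalemic 14, esterification with (S)-O-methylmandelic acid (EDC, DMAP cat., CH2Cl2, 0 °C) gives the O-methylmandelate F2, together with the diastereomeric ester of the minor enantiomer F3. The two are separated by chromatography or crystallisation. Reductive cleavage of F2 (DIBAL-H, CH2Cl2, −78 °C) returns 14 as a single enantiomer, where the route is rejoined.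

3. Step 9. Oxidative addition and carbene transfer at the ortho-alkoxy, electron-rich aryl iodide may be slow relative to decomposition of the diazo ester, giving low conversion. Fallback: enolate arylation followed by diazo transfer. Setting out from 11, Pd(PPh3)4-catalysed coupling with the Reformatsky reagent BrZnCH2CO2Et (THF/DMPU, 60 °C, selective for C–I) gives the arylacetate F4. Regitz diazo transfer (p-ABSA, DBU, MeCN, 0 °C to rt) then gives 12, where the route is rejoined.

## Further compounds

F1 | step 15 | [(2S,3R,4R)-4-({(2S,3S)-3-[(tert-butyldimethylsilyloxy)methyl]-7-methoxy-2-[3-methoxy-4-(triisopropylsilyloxy)phenyl]-2,3-dihydrobenzofuran-5-yl}methyl)-2-[3,5-dimethoxy-4-(triisopropylsilyloxy)phenyl]oxolan-3-yl]methanol | COc1cc([C@H]2Oc3c(OC)cc(C[C@H]5CO[C@H](c6cc(OC)c(O[Si](C(C)C)(C(C)C)C(C)C)c(OC)c6)[C@H]5CO)cc3[C@H]2CO[Si](C)(C)C(C)(C)C)ccc1O[Si](C(C)C)(C(C)C)C(C)C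
F2 | step 10 | (S)-O-methylmandelate of 14, (2S,3S) series | COc1cc([C@H]2Oc3c(OC)cc(Br)cc3[C@H]2COC(=O)[C@@H](OC)c4ccccc4)ccc1O[Si](C(C)C)(C(C)C)C(C)C
F3 | step 10 | (S)-O-methylmandelate of the enantiomer of 14, (2R,3R) series | COc1cc([C@@H]2Oc3c(OC)cc(Br)cc3[C@@H]2COC(=O)[C@@H](OC)c4ccccc4)ccc1O[Si](C(C)C)(C(C)C)C(C)C
F4 | step 9 | ethyl 2-(5-bromo-3-methoxy-2-{[3-methoxy-4-(triisopropylsilyloxy)benzyl]oxy}phenyl)acetate | CCOC(=O)Cc1cc(Br)cc(OC)c1OCc2ccc(O[Si](C(C)C)(C(C)C)C(C)C)c(OC)c2
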